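In a one-step world, with c(coupling partner) held fixed, starting material decays on one clock, whatever its charge, and a shorter clock in a smaller charge is the sign that the catalyst is not simply passing molecules through.

| setting | south-east | north-east | south-west | west | north-west |
|---|---|---|---|---|---|
| starting material | 0.0500 M | 0.0200 M | 0.0500 M | 0.0250 M | 0.0500 M |
| coupling partner | 0.100 M | 0.0700 M | 0.150 M | 0.100 M | 0.100 M |
| catalyst | 5.00 × 10⁻⁴ M | 5.00 × 10⁻⁴ M | 5.00 × 10⁻⁴ M | 5.00 × 10⁻⁴ M | 5.00 × 10⁻⁴ M |
| target |  |  |  |  | 0.0150 M |
| time |  |  |  |  | 7.3 min |

| run | time / min | [target] / M |
|---|---|---|
| south-east run | 1.5 | 0.0081 |
| south-east run | 2.9 | 0.0149 |
| south-east run | 4.4 | 0.0205 |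
| south-east run | 5.8 | 0.0266 |
| south-east run | 7.3 | 0.0294 |
| north-east run | 1.5 | 0.0026 |
| north-east run | 2.9 | 0.0052 |
| north-east run | 4.4 | 0.0079 |
| north-east run | 5.8 | 0.0091 |
| north-east run | 7.3 | 0.0106 |
| south-west run | 1.5 | 0.0102 |
| south-west run | 2.9 | 0.0177 |
| south-west run | 4.4 | 0.0240 |
| south-west run | 5.8 | 0.0282 |
| south-west run | 7.3 | 0.0332 |
| west run | 1.5 | 0.0052 |
| west run | 2.9 | 0.0082 |
| west run | 4.4 | 0.0117 |
| west run | 5.8 | 0.0135 |
| west run | 7.3 | 0.0160 |

(standard deviation of a reading: 5 × 10⁻⁴ M)

- Overall: starting material + coupling partner -> target, with catalyst as catalyst.
- Constant volume, constant temperature.
- What is held in complexes is read along with the free species.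
- An order is taken over about fifteen percent of the charge, up and down.
- A share of target counts the target that was charged too.

- the power of [coupling partner] that the first rate follows, about the charge of the south-east run; measure it at two percent of starting material made into target
- the power of [starting material] that the first rate follows, about the charge of the south-east run; measure it at two percent of starting material made into target (one fixed amount of target, the same in the runs compared)
- the north-east run starts with 0.0300 M less of starting material and of coupling partner than the south-east run, and with no target. Compared where both hold the same amount of starting material, once fifteen percent of what the north-east run was charged with has turned into target, is the north-east run faster, slower or alike (within a tenth)?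
- target in the north-west run at 7.3 min, as a share of the starting material charged

The last south-east reading gives 8.23 min for the clock, which I define as the time of a reading divided by the natural logarithm of charged over remaining starting material. This is the pseudo-first-order time of the run, taken as an average over everything up to that reading.

The ladder runs from the catalyst's turn through the reading to the clock. At that pace, one catalyst makes one target in 0.0823 min. The first reading, at 1.5 min, comes later than that, and the clock is longer again. So each south-east reading sees a catalyst that has turned many times, about 18.2 by the first reading, while one turn uses 1.00% of the charged starting material. I therefore read the catalyst's forms as following the composition of the moment.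

The clock of the west run, with its smaller charge, is 7.15 min, shorter than the south-east one. My order in starting material is therefore 0.796. The south-west clock is 6.69 min, which gives 0.510 for the coupling partner. I use last readings because scatter is a smaller share of the last west reading, 3.12%, than of the first, 9.62%. If the charged target leaves the clock alone, the north-west run ends at 88.8%. I reckon nothing of my own for the comparison of the north-east and south-east runs.

The forecast, working from initial rates, says 0.6 for the coupling partner, 0.7 for the starting material, alike, and 87%. On the comparison, its grounds are that there is “no clear product inhibition or catalyst death”. My order in starting material is higher than the forecast's, and my share is slightly higher.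

The flask ran on this scheme:

    catalyst + starting material ⇌ catalyst-substrate complex, settled at all times (5.120 /M)
    catalyst-substrate complex + coupling partner → target + catalyst + by-product (1500 /M/min)
    2 coupling partner ⇌ idle reagent dimer, settled at all times (9.380 /M)
    catalyst + coupling partner ⇌ idle catalyst-reagent complex, settled at all times (6.290 /M)

The flask gives 0.54 for the coupling partner, 0.86 for the starting material, alike at a ratio of 1.0, and 87.9%, so the forecast's 0.7 stands below the flask's order. Through the 7.3 min of the north-west run, catalyst-substrate complex met coupling partner beside the charged target, and the share newly made gives a clock of 8.43 min, against 8.23 min in the south-east run. In the west run the same step brought target to a quarter of the charge at 2.14 min, where its clock gives 2.06 min.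

The earlier runs and the new flask come from a simulation for an exercise.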